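**Retrosynthetic overview**

1. Target 33 ⇐ dimethyl ester 32 ⇐ pyran ring (O–C8–C9–C11–C12–C13) closed last, by 6-endo attack of the C8 hydroxyl on C13 of a (12S,13R) vinyl epoxide. The epoxide comes from a C12 aldehyde by Z-iodo-olefination, hydroxymethyl Stille coupling, Sharpless epoxidation, oxidation and methylenation.
2. C1H2–C2O2H ⇐ C10 vinyl (hydroboration, oxidation). C8(OH)CH3 and C7H2 ⇐ C7 ketone (α′-methylation, Rubottom oxidation, enol triflate reduction). C5 ⇐ Li/NH3 reduction of a C5=C6 enone made by Mukaiyama–Michael addition of the isobutyrate ketene acetal (C3, C4) and Saegusa–Ito oxidation.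
3. Feature on which the strategy rests: in the cyclohexane C5–C6–C7–C8–C9–C10, quaternary C10 (C20 methyl, C1 arm) adjoins C9 with the C1 and C11 arms trans, and C7 (para to C10) can carry oxygen. This is the retron of a [4+2] addition of a 1-amino-3-siloxybutadiene (C5–C6–C7–C8) to (E)-2-methyl-5-silyloxypent-2-enal (C1, C10, C20, C9, C11, C12), forming C5–C10 and C8–C9.
4. Ring order: cyclohexane first (step 4), pyran last (step 26). The enal is made from propane-1,3-diol in three steps.

Key step: step 4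

**Remarks before the steps**

- Numbering: labdane locants are used throughout (C4(CH3)2–C3 on C5; C20 and C1–C2 on C10; C17 on C8; C16 and C14=C15 on C13). β is the face of the cyclohexane that carries C20, α the opposite face.
- Assumption: (R,R)-1-naphthyl-TADDOL is taken to expose the enal face that leads to (1S,6R)-8, by analogy with α-substituted acroleins. The (S,S)-catalyst is equally available if the first run shows the opposite sense.
- Choices: the C12 oxygen is carried as a TIPS ether (no aryl group) because it must pass the dissolving-metal step. Activation in step 4 is by a hydrogen-bond donor because the enamine diene would bind a metal Lewis acid.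

**Route**

Step 1
Reactants: 1 propane-1,3-diol
Product: 2 3-(triisopropylsilyloxy)propan-1-ol
Conditions: NaH (1.0 equiv), THF, 0 °C → rt; TIPSCl (1.0 equiv)
Reagents that add atoms: triisopropylsilyl chloride, CC(C)[Si](Cl)(C(C)C)C(C)C
Why: O-silylation of the sparingly soluble monosodium alkoxide of the symmetric diol, which should react once only; no stereocentre.

Step 2
Reactants: 2 3-(triisopropylsilyloxy)propan-1-ol
Product: 3 3-(triisopropylsilyloxy)propanal
Conditions: TEMPO (10 mol %), PhI(OAc)2 (1.1 equiv), CH2Cl2, rt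
Reagents that add atoms: none
Why: Oxoammonium (TEMPO) oxidation stops at the aldehyde and is base-free, so the β-silyloxy aldehyde should not eliminate.

Step 3
Reactants: 3 3-(triisopropylsilyloxy)propanal; 4 2-(triphenylphosphoranylidene)propanal
Product: 5 (E)-2-methyl-5-(triisopropylsilyloxy)pent-2-enal
Conditions: PhMe, 80 °C
Reagents that add atoms: none
Why: Wittig olefination with a formyl-stabilised ylide should give the E-trisubstituted enal, whose geometry later fixes C9 relative to C10.

Step 4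
Reactants: 5 (E)-2-methyl-5-(triisopropylsilyloxy)pent-2-enal; 6 (E)-3-(tert-butyldimethylsilyloxy)-N,N-dimethylbuta-1,3-dien-1-amine
Product: 8 (1S,6R)-1-methyl-4-oxo-6-[2-(triisopropylsilyloxy)ethyl]cyclohex-2-ene-1-carbaldehyde, via aminosiloxycyclohexene cycloadduct 7 (not isolated)
Conditions: (R,R)-1-naphthyl-TADDOL (20 mol %), PhMe, −78 → −40 °C; then 1 M HCl, THF, 0 °C
Reagents that add atoms: none
Why: Diels–Alder reaction under hydrogen-bond (general-acid) catalysis: the TADDOL hydroxyl binds the formyl oxygen, lowers the enal LUMO and shields one enal face, and the push–pull diene adds in a concerted, asynchronous [4+2] event in which its CH2 terminus (C8) bonds to the enal β-carbon C9 and its amino-bearing terminus (C5) to the α-carbon C10. The closest known reaction is the TADDOL-catalysed cycloaddition of this same diene with α-substituted acroleins. The cyclohexane C5–C10 is the only ring closed, by an intermolecular cycloaddition that is suprafacial on both partners. C10 and C9 are created together: their absolute configuration comes from the catalyst-selected enal face and their relative configuration (C1 formyl trans to C11) from the E geometry of 5, while the endo-derived amino centre C5 of 7 is erased when acid hydrolyses the silyl enol ether and eliminates dimethylamine to give the C5=C6–C7=O enone. The step needs regio-, enantiofacial and chemoselectivity: the donor pattern of the diene (largest HOMO coefficient at C8) against the enal β-carbon secures the regiochemistry, the catalyst the enantioface, and the aldehyde survives the cold acid work-up because C10 is quaternary. The β-alkyl group of 5 slows the addition, which is why the bath is allowed to rise to −40 °C.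

Step 5
Reactants: 8 (1S,6R)-1-methyl-4-oxo-6-[2-(triisopropylsilyloxy)ethyl]cyclohex-2-ene-1-carbaldehyde
Product: 9 4-methyl-4-vinyl-5-[2-(triisopropylsilyloxy)ethyl]cyclohex-2-en-1-one (10β-methyl, 10α-vinyl, 9β side chain)
Conditions: Ph3PCH3Br, KHMDS, THF, 0 °C; then 8 (1.05 equiv ylide), −78 → 0 °C
Reagents that add atoms: methyltriphenylphosphonium bromide, C[P+](c1ccccc1)(c1ccccc1)c1ccccc1.[Br-]
Why: Wittig methylenation, in which the small ylide at −78 °C should take the aldehyde well before the conjugated ketone; the vinyl group is the masked C1–C2 acid and no centre can epimerise.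

Step 6
Reactants: 9 4-methyl-4-vinyl-5-[2-(triisopropylsilyloxy)ethyl]cyclohex-2-en-1-one; 10 1-methoxy-2-methyl-1-(trimethylsilyloxy)prop-1-ene
Product: 11 methyl 2-methyl-2-[1-methyl-6-[2-(triisopropylsilyloxy)ethyl]-4-(trimethylsilyloxy)-1-vinylcyclohex-3-en-2-yl]propanoate (C5 epimers; 5α-C4 isomer drawn)
Conditions: Tf2NH (2 mol %), CH2Cl2, −78 → −40 °C; Et3N quench
Reagents that add atoms: none
Why: Mukaiyama–Michael addition: silyl triflimide formed in situ activates the enone, the ketene acetal attacks C5 and the silyl group passes to the C7 oxygen, giving the C6=C7 enol ether regiospecifically; attack anti to the pseudo-axial C20 methyl should put C4 on the α face, which does not matter because C5 is flattened again in step 7.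

Step 7
Reactants: 11 Michael adduct (TMS enol ether, used crude)
Product: 12 methyl 2-methyl-2-[6-methyl-3-oxo-5-[2-(triisopropylsilyloxy)ethyl]-6-vinylcyclohex-1-en-1-yl]propanoate
Conditions: Pd(OAc)2 (1.05 equiv), MeCN, rt
Reagents that add atoms: none
Why: Saegusa–Ito oxidation: the palladium enolate at C6 loses H5 by β-hydride elimination and restores the C5=C6 enone, now carrying C4; the terminal vinyl and the ester are inert.

Step 8
Reactants: 12 C5-substituted enone
Product: 13 methyl 2-methyl-2-[4,6-dimethyl-3-oxo-5-[2-(triisopropylsilyloxy)ethyl]-6-vinylcyclohex-1-en-1-yl]propanoate (C8 methyl trans to the C11 arm, major)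
Conditions: LDA, THF, −78 °C; MeI, −78 → −30 °C
Reagents that add atoms: iodomethane, CI
Why: Kinetic α′-enolate alkylation: C8 is the only enolisable carbon (C4 and C10 are quaternary), so C17 should enter regiospecifically, anti to the C11 arm; the C8 configuration is set again in step 11.

Step 9
Reactants: 13 α′-methyl enone
Product: 14 methyl 2-methyl-2-[2,4-dimethyl-5-oxo-3-[2-(triisopropylsilyloxy)ethyl]-2-vinylcyclohexyl]propanoate (5α-H; C4 arm, C20 and C11 arm β)
Conditions: Li (2.3 equiv), NH3(l)–THF, t-BuOH (1 equiv), −78 °C; NH4Cl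
Reagents that add atoms: none
Why: Dissolving-metal (Birch-type) enone reduction: the β-carbanion should be protonated axially from the α face in the half-chair with the C11 arm equatorial and C20 axial, giving the more stable arrangement (H5 α, C4 arm equatorial β) as in trans-decalin formation; the isolated vinyl, the TIPS ether and the very hindered ester should survive a titrated amount of lithium.

Step 10
Reactants: 14 saturated C7 ketone
Product: 15 methyl 2-methyl-2-[2,4-dimethyl-3-[2-(triisopropylsilyloxy)ethyl]-5-(trimethylsilyloxy)-2-vinylcyclohex-4-en-1-yl]propanoate (C7=C8 enol ether)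
Conditions: TMSCl, NaI, Et3N, MeCN, rt
Reagents that add atoms: chlorotrimethylsilane, C[Si](C)(C)Cl
Why: Silyl enol ether formation with in-situ iodotrimethylsilane and amine under equilibrating conditions should favour the more substituted C7=C8 isomer over the C6=C7 one.

Step 11
Reactants: 15 C7=C8 silyl enol ether (used crude)
Product: 16 methyl 2-methyl-2-[2,4-dimethyl-5-oxo-3-[2-(triisopropylsilyloxy)ethyl]-4-(trimethylsilyloxy)-2-vinylcyclohexyl]propanoate (8α-OTMS, 8β-CH3)
Conditions: mCPBA (1.05 equiv), CH2Cl2, −20 → 0 °C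
Reagents that add atoms: 3-chloroperoxybenzoic acid, O=C(OO)c1cccc(Cl)c1
Why: Rubottom oxidation: the peracid should epoxidise the electron-rich enol ether (not the monosubstituted alkene) from the α face, away from the C11 arm and the axial C20 methyl, and 1,4-silyl migration then gives the silyloxy ketone with C8 set (O α, C17 β).

Step 12
Reactants: 16 8α-silyloxy C7 ketone
Product: 17 methyl 2-methyl-2-[2,4-dimethyl-3-[2-(triisopropylsilyloxy)ethyl]-5-(trifluoromethylsulfonyloxy)-4-(trimethylsilyloxy)-2-vinylcyclohex-5-en-1-yl]propanoate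
Conditions: KHMDS, THF, −78 °C; PhNTf2
Reagents that add atoms: N-phenylbis(trifluoromethanesulfonimide), O=S(=O)(N(c1ccccc1)S(=O)(=O)C(F)(F)F)C(F)(F)F
Why: Enol triflate formation: with C8 quaternary the ketone can enolise only towards C6, so O-sulfonylation of the potassium enolate is regiospecific.

Step 13
Reactants: 17 C6=C7 enol triflate
Product: 18 methyl 2-methyl-2-[2,4-dimethyl-3-[2-(triisopropylsilyloxy)ethyl]-4-(trimethylsilyloxy)-2-vinylcyclohex-5-en-1-yl]propanoate
Conditions: Pd(OAc)2 (5 mol %), PPh3 (10 mol %), Bu3N, HCO2H, DMF, 60 °C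
Reagents that add atoms: none
Why: Palladium-catalysed formate reduction of the enol triflate (oxidative addition, hydride transfer, reductive elimination) removes the C7 oxygen and leaves a C6=C7 alkene.

Step 14
Reactants: 18 C6=C7 alkene with C10 vinyl
Product: 19 methyl 2-[4-hydroxy-2-(2-hydroxyethyl)-2,4-dimethyl-3-[2-(triisopropylsilyloxy)ethyl]cyclohex-5-en-1-yl]-2-methylpropanoate
Conditions: 9-BBN, THF, 0 → 50 °C; NaOH, H2O2, MeOH–H2O, 0 °C → rt
Reagents that add atoms: hydrogen peroxide, OO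
Why: Hydroboration–oxidation: 9-BBN should add only to the monosubstituted C1=C2 vinyl group (boron on C2) and not to the ring alkene flanked by C5 and quaternary C8; the alkaline methanolic work-up also cleaves the tertiary TMS ether.

Step 15
Reactants: 19 unsaturated diol
Product: 20 methyl 2-[4-hydroxy-2-(2-hydroxyethyl)-2,4-dimethyl-3-[2-(triisopropylsilyloxy)ethyl]cyclohexyl]-2-methylpropanoate
Conditions: H2 (1 atm), PtO2, EtOAc, rt
Reagents that add atoms: none
Why: Heterogeneous hydrogenation of the cis-disubstituted ring alkene; C6 and C7 become CH2, so no stereocentre is made, and platinum is chosen to avoid allylic C–O hydrogenolysis at C8.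

Step 16
Reactants: 20 saturated diol
Product: 21 {3-hydroxy-6-(1-methoxy-2-methyl-1-oxopropan-2-yl)-1,3-dimethyl-2-[2-(triisopropylsilyloxy)ethyl]cyclohexyl}acetic acid
Conditions: TEMPO (20 mol %), PhI(OAc)2 (2.2 equiv), MeCN–H2O (1:1), rt
Reagents that add atoms: water, O
Why: TEMPO/PhI(OAc)2 oxidation in aqueous acetonitrile takes the primary C2 alcohol through the aldehyde hydrate to the acid and leaves the tertiary C8 alcohol untouched.

Step 17
Reactants: 21 C2 acid
Product: 22 methyl 2-{4-hydroxy-2-(2-methoxy-2-oxoethyl)-2,4-dimethyl-3-[2-(triisopropylsilyloxy)ethyl]cyclohexyl}-2-methylpropanoate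
Conditions: TMSCHN2, PhMe–MeOH (4:1), 0 °C
Reagents that add atoms: (trimethylsilyl)diazomethane, C[Si](C)(C)C=[N+]=[N-]
Why: O-methylation of the carboxylic acid by the diazoalkane under neutral conditions, which avoids any acid-mediated lactonisation onto the C8 hydroxyl.

Step 18
Reactants: 22 diester with C12–OTIPS
Product: 23 methyl 2-[4-hydroxy-3-(2-hydroxyethyl)-2-(2-methoxy-2-oxoethyl)-2,4-dimethylcyclohexyl]-2-methylpropanoate
Conditions: TBAF, AcOH, THF, rt
Reagents that add atoms: none
Why: Fluoride-mediated Si–O cleavage; buffering with acetic acid protects the methyl esters.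

Step 19
Reactants: 23 diol diester
Product: 24 methyl 2-{2-(2-methoxy-2-oxoethyl)-2,4-dimethyl-4-(triethylsilyloxy)-3-[2-(triethylsilyloxy)ethyl]cyclohexyl}-2-methylpropanoate
Conditions: TESOTf, 2,6-lutidine, CH2Cl2, −78 → 0 °C
Reagents that add atoms: triethylsilyl trifluoromethanesulfonate, CC[Si](CC)(CC)OS(=O)(=O)C(F)(F)F
Why: Silylation with the silyl triflate, which is reactive enough for the tertiary C8 alcohol as well as the primary C12 alcohol.

Step 20
Reactants: 24 bis-TES ether
Product: 25 methyl 2-[2-(2-methoxy-2-oxoethyl)-2,4-dimethyl-3-(2-oxoethyl)-4-(triethylsilyloxy)cyclohexyl]-2-methylpropanoate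
Conditions: (COCl)2, DMSO, CH2Cl2, −78 → −40 °C; Et3N, → 0 °C
Reagents that add atoms: none
Why: Swern oxidation applied directly to the primary triethylsilyl ether: the activated sulfonium species exchanges with the unhindered primary Si–O bond and base then gives the C12 aldehyde, while the tertiary TES ether cannot react.

Step 21
Reactants: 25 C12 aldehyde
Product: 26 methyl 2-{3-[(2Z)-3-iodobut-2-en-1-yl]-2-(2-methoxy-2-oxoethyl)-2,4-dimethyl-4-(triethylsilyloxy)cyclohexyl}-2-methylpropanoate
Conditions: EtPPh3I, n-BuLi, THF, 0 °C; I2, −78 °C; NaHMDS, −20 °C; then 25, −78 °C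
Reagents that add atoms: ethyltriphenylphosphonium iodide, CC[P+](c1ccccc1)(c1ccccc1)c1ccccc1.[I-]; iodine, II
Why: Stork–Zhao olefination: the α-iodo ylide should give the (Z)-2-iodo-2-alkene (iodine cis to C11) under kinetic control, and the esters tolerate the ylide at −78 °C.

Step 22
Reactants: 26 (Z)-vinyl iodide
Product: 27 methyl 2-{3-[(2Z)-4-hydroxy-3-methylbut-2-en-1-yl]-2-(2-methoxy-2-oxoethyl)-2,4-dimethyl-4-(triethylsilyloxy)cyclohexyl}-2-methylpropanoate
Conditions: Bu3SnCH2OH, Pd(PPh3)4 (10 mol %), PhMe, 90 °C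
Reagents that add atoms: (tributylstannyl)methanol, CCCC[Sn](CCCC)(CCCC)CO
Why: Stille cross-coupling transfers the hydroxymethyl group with retention of alkene geometry, giving the (Z)-2-methyl allylic alcohol without a hydride step that would touch the esters.

Step 23
Reactants: 27 (Z)-allylic alcohol
Product: 28 methyl 2-{3-{[(2S,3R)-3-(hydroxymethyl)-3-methyloxiran-2-yl]methyl}-2-(2-methoxy-2-oxoethyl)-2,4-dimethyl-4-(triethylsilyloxy)cyclohexyl}-2-methylpropanoate (12S,13R epoxide)
Conditions: Ti(OiPr)4 (20 mol %), D-(−)-DET (24 mol %), t-BuOOH, 4 Å MS, CH2Cl2, −20 °C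
Reagents that add atoms: tert-butyl hydroperoxide, CC(C)(C)OO
Why: Sharpless asymmetric epoxidation: the titanium–tartrate complex binds the allylic alkoxide and delivers oxygen under reagent control, and D-(−)-DET is the antipode that gives the (2R,3S)-epoxy alcohol from a Z-allylic alcohol, i.e. 12S,13R here.

Step 24
Reactants: 28 epoxy alcohol
Product: 29 the corresponding epoxy aldehyde (C14 formyl on C13; epoxide as in 28)
Conditions: SO3·py, DMSO, iPr2NEt, CH2Cl2, 0 °C
Reagents that add atoms: none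
Why: Parikh–Doering oxidation; the epoxy aldehyde has no α-hydrogen and cannot epimerise.

Step 25
Reactants: 29 epoxy aldehyde
Product: 30 methyl 2-{3-{[(2S,3R)-3-ethenyl-3-methyloxiran-2-yl]methyl}-2-(2-methoxy-2-oxoethyl)-2,4-dimethyl-4-(triethylsilyloxy)cyclohexyl}-2-methylpropanoate
Conditions: Ph3PCH3Br, NaHMDS, THF, 0 °C; then 29, −78 → 0 °C
Reagents that add atoms: methyltriphenylphosphonium bromide, C[P+](c1ccccc1)(c1ccccc1)c1ccccc1.[Br-]
Why: Wittig methylenation gives the vinyl epoxide, whose vinyl group will stabilise positive charge at C13.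

Step 26
Reactants: 30 vinyl epoxide with C8–OTES
Product: 32 dimethyl ester of the target (8α,13-epoxide; 12β-OH; 13β-vinyl; 13α-CH3), via hydroxy vinyl epoxide 31 (not isolated)
Conditions: TBAF, AcOH, THF, 0 °C → rt; then CSA (0.2 equiv), CH2Cl2, −20 → 0 °C
Reagents that add atoms: none
Why: Fluoride desilylation then acid-catalysed hydroxy-epoxide cyclisation: the protonated epoxide should open at the tertiary, allylic C13 rather than at C12, so the C8 hydroxyl closes the pyran 6-endo (not 5-exo) with inversion at C13 (vinyl axial, cis to C17), while the untouched C12–O bond becomes the equatorial 12β-hydroxyl.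

Step 27
Reactants: 32 pyran dimethyl ester
Product: 33 2-[(2S,3S,4aS,5R,6S,8aS)-5-(carboxymethyl)-2-ethenyl-3-hydroxy-2,5,8a-trimethyloctahydro-2H-chromen-6-yl]-2-methylpropanoic acid (CNP0325408.2)
Conditions: NaSEt, DMF, 90 °C; then 1 M HCl to pH 3, 0 °C
Reagents that add atoms: none
Why: SN2 O-demethylation by thiolate at the ester methyl groups is insensitive to the steric shielding of the C3 carbonyl and leaves the ether, alkene and alcohol alone; careful acidification gives the diacid.

**Compound list**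

1 | propane-1,3-diol | OCCCO | starting material
2 | 3-(triisopropylsilyloxy)propan-1-ol | CC(C)[Si](OCCCO)(C(C)C)C(C)C | intermediate
3 | 3-(triisopropylsilyloxy)propanal | CC(C)[Si](OCCC=O)(C(C)C)C(C)C | intermediate
4 | 2-(triphenylphosphoranylidene)propanal | CC(C=O)=P(c1ccccc1)(c1ccccc1)c1ccccc1 | starting material
5 | (E)-2-methyl-5-(triisopropylsilyloxy)pent-2-enal | O=C/C(C)=C/CCO[Si](C(C)C)(C(C)C)C(C)C | intermediate
6 | (E)-3-(tert-butyldimethylsilyloxy)-N,N-dimethylbuta-1,3-dien-1-amine | CN(C)/C=C/C(=C)O[Si](C)(C)C(C)(C)C | starting material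
7 | 4-(tert-butyldimethylsilyloxy)-2-(dimethylamino)-1-methyl-6-[2-(triisopropylsilyloxy)ethyl]cyclohex-3-ene-1-carbaldehyde (endo adduct, NMe2 cis to CHO) | CC(C)(C)[Si](C)(C)OC1=C[C@@H](N(C)C)[C@@](C)(C=O)[C@H](CCO[Si](C(C)C)(C(C)C)C(C)C)C1 | intermediate (not isolated)
8 | (1S,6R)-1-methyl-4-oxo-6-[2-(triisopropylsilyloxy)ethyl]cyclohex-2-ene-1-carbaldehyde | O=C1C=C[C@@](C)(C=O)[C@H](CCO[Si](C(C)C)(C(C)C)C(C)C)C1 | intermediate
9 | 4-methyl-4-vinyl-5-[2-(triisopropylsilyloxy)ethyl]cyclohex-2-en-1-one (vinyl trans to side chain) | O=C1C=C[C@@](C)(C=C)[C@H](CCO[Si](C(C)C)(C(C)C)C(C)C)C1 | intermediate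
10 | 1-methoxy-2-methyl-1-(trimethylsilyloxy)prop-1-ene | COC(O[Si](C)(C)C)=C(C)C | starting material
11 | methyl 2-methyl-2-[1-methyl-6-[2-(triisopropylsilyloxy)ethyl]-4-(trimethylsilyloxy)-1-vinylcyclohex-3-en-2-yl]propanoate (major C5 epimer drawn) | C[Si](C)(C)OC1=C[C@@H](C(C)(C)C(=O)OC)[C@@](C)(C=C)[C@H](CCO[Si](C(C)C)(C(C)C)C(C)C)C1 | intermediate
12 | methyl 2-methyl-2-[6-methyl-3-oxo-5-[2-(triisopropylsilyloxy)ethyl]-6-vinylcyclohex-1-en-1-yl]propanoate | O=C1C=C(C(C)(C)C(=O)OC)[C@@](C)(C=C)[C@H](CCO[Si](C(C)C)(C(C)C)C(C)C)C1 | intermediate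
13 | methyl 2-methyl-2-[4,6-dimethyl-3-oxo-5-[2-(triisopropylsilyloxy)ethyl]-6-vinylcyclohex-1-en-1-yl]propanoate (C8 methyl trans to side chain) | O=C1C=C(C(C)(C)C(=O)OC)[C@@](C)(C=C)[C@H](CCO[Si](C(C)C)(C(C)C)C(C)C)[C@H]1C | intermediate
14 | methyl 2-methyl-2-[2,4-dimethyl-5-oxo-3-[2-(triisopropylsilyloxy)ethyl]-2-vinylcyclohexyl]propanoate (5α-H) | O=C1C[C@H](C(C)(C)C(=O)OC)[C@@](C)(C=C)[C@H](CCO[Si](C(C)C)(C(C)C)C(C)C)[C@H]1C | intermediate
15 | methyl 2-methyl-2-[2,4-dimethyl-3-[2-(triisopropylsilyloxy)ethyl]-5-(trimethylsilyloxy)-2-vinylcyclohex-4-en-1-yl]propanoate | C[Si](C)(C)OC1=C(C)[C@@H](CCO[Si](C(C)C)(C(C)C)C(C)C)[C@](C)(C=C)[C@@H](C(C)(C)C(=O)OC)C1 | intermediate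
16 | methyl 2-methyl-2-[2,4-dimethyl-5-oxo-3-[2-(triisopropylsilyloxy)ethyl]-4-(trimethylsilyloxy)-2-vinylcyclohexyl]propanoate (8α-OTMS, 8β-CH3) | C[Si](C)(C)O[C@@]1(C)C(=O)C[C@H](C(C)(C)C(=O)OC)[C@@](C)(C=C)[C@@H]1CCO[Si](C(C)C)(C(C)C)C(C)C | intermediate
17 | C6=C7 enol triflate of 16 | C[Si](C)(C)O[C@@]1(C)C(OS(=O)(=O)C(F)(F)F)=C[C@H](C(C)(C)C(=O)OC)[C@@](C)(C=C)[C@@H]1CCO[Si](C(C)C)(C(C)C)C(C)C | intermediate
18 | methyl 2-methyl-2-[2,4-dimethyl-3-[2-(triisopropylsilyloxy)ethyl]-4-(trimethylsilyloxy)-2-vinylcyclohex-5-en-1-yl]propanoate | C[Si](C)(C)O[C@@]1(C)C=C[C@H](C(C)(C)C(=O)OC)[C@@](C)(C=C)[C@@H]1CCO[Si](C(C)C)(C(C)C)C(C)C | intermediate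
19 | methyl 2-[4-hydroxy-2-(2-hydroxyethyl)-2,4-dimethyl-3-[2-(triisopropylsilyloxy)ethyl]cyclohex-5-en-1-yl]-2-methylpropanoate | O[C@@]1(C)C=C[C@H](C(C)(C)C(=O)OC)[C@@](C)(CCO)[C@@H]1CCO[Si](C(C)C)(C(C)C)C(C)C | intermediate
20 | methyl 2-[4-hydroxy-2-(2-hydroxyethyl)-2,4-dimethyl-3-[2-(triisopropylsilyloxy)ethyl]cyclohexyl]-2-methylpropanoate | O[C@@]1(C)CC[C@H](C(C)(C)C(=O)OC)[C@@](C)(CCO)[C@@H]1CCO[Si](C(C)C)(C(C)C)C(C)C | intermediate
21 | {3-hydroxy-6-(1-methoxy-2-methyl-1-oxopropan-2-yl)-1,3-dimethyl-2-[2-(triisopropylsilyloxy)ethyl]cyclohexyl}acetic acid | O[C@@]1(C)CC[C@H](C(C)(C)C(=O)OC)[C@@](C)(CC(=O)O)[C@@H]1CCO[Si](C(C)C)(C(C)C)C(C)C | intermediate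
22 | methyl 2-{4-hydroxy-2-(2-methoxy-2-oxoethyl)-2,4-dimethyl-3-[2-(triisopropylsilyloxy)ethyl]cyclohexyl}-2-methylpropanoate | O[C@@]1(C)CC[C@H](C(C)(C)C(=O)OC)[C@@](C)(CC(=O)OC)[C@@H]1CCO[Si](C(C)C)(C(C)C)C(C)C | intermediate
23 | methyl 2-[4-hydroxy-3-(2-hydroxyethyl)-2-(2-methoxy-2-oxoethyl)-2,4-dimethylcyclohexyl]-2-methylpropanoate | O[C@@]1(C)CC[C@H](C(C)(C)C(=O)OC)[C@@](C)(CC(=O)OC)[C@@H]1CCO | intermediate
24 | bis(triethylsilyl) ether of 23 | CC[Si](CC)(CC)O[C@@]1(C)CC[C@H](C(C)(C)C(=O)OC)[C@@](C)(CC(=O)OC)[C@@H]1CCO[Si](CC)(CC)CC | intermediate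
25 | C12 aldehyde with C8–OTES | CC[Si](CC)(CC)O[C@@]1(C)CC[C@H](C(C)(C)C(=O)OC)[C@@](C)(CC(=O)OC)[C@@H]1CC=O | intermediate
26 | (Z)-vinyl iodide (iodine cis to C11) | CC[Si](CC)(CC)O[C@@]1(C)CC[C@H](C(C)(C)C(=O)OC)[C@@](C)(CC(=O)OC)[C@@H]1C/C=C(/C)I | intermediate
27 | (Z)-2-methyl allylic alcohol (CH2OH cis to C11) | CC[Si](CC)(CC)O[C@@]1(C)CC[C@H](C(C)(C)C(=O)OC)[C@@](C)(CC(=O)OC)[C@@H]1C/C=C(/C)CO | intermediate
28 | (12S,13R)-epoxy alcohol | CC[Si](CC)(CC)O[C@@]1(C)CC[C@H](C(C)(C)C(=O)OC)[C@@](C)(CC(=O)OC)[C@@H]1C[C@@H]2O[C@]2(C)CO | intermediate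
29 | epoxy aldehyde (epoxide as in 28) | CC[Si](CC)(CC)O[C@@]1(C)CC[C@H](C(C)(C)C(=O)OC)[C@@](C)(CC(=O)OC)[C@@H]1C[C@@H]2O[C@]2(C)C=O | intermediate
30 | (12S,13R)-vinyl epoxide with C8–OTES | CC[Si](CC)(CC)O[C@@]1(C)CC[C@H](C(C)(C)C(=O)OC)[C@@](C)(CC(=O)OC)[C@@H]1C[C@@H]2O[C@]2(C)C=C | intermediate
31 | (12S,13R)-vinyl epoxide with free C8–OH | O[C@@]1(C)CC[C@H](C(C)(C)C(=O)OC)[C@@](C)(CC(=O)OC)[C@@H]1C[C@@H]2O[C@]2(C)C=C | intermediate (not isolated)
32 | dimethyl ester of the target | C=C[C@]1(C)O[C@@]2(C)CC[C@H](C(C)(C)C(=O)OC)[C@@](C)(CC(=O)OC)[C@@H]2C[C@@H]1O | intermediate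
33 | 2-[(2S,3S,4aS,5R,6S,8aS)-5-(carboxymethyl)-2-ethenyl-3-hydroxy-2,5,8a-trimethyloctahydro-2H-chromen-6-yl]-2-methylpropanoic acid | C=C[C@]1(C)O[C@@]2(C)CC[C@H](C(C)(C)C(=O)O)[C@@](C)(CC(=O)O)[C@@H]2C[C@@H]1O | target

**Step count and risks**

Total step count: 27. Longest linear sequence: 27 steps (1 → 33); compounds 4, 6 and 10 are purchased.

Step 4 (key cycloaddition). The β-alkyl group of 5 may slow the hydrogen-bond-catalysed addition so much that, at the temperature needed for turnover, the uncatalysed pathway competes and enantiofacial control is eroded. The fallback replaces catalyst control by a stoichiometric chiral controller on the diene; it sets out from 5 and returns at 8. Condensation of (E)-4-methoxybut-3-en-2-one with (2R,5R)-2,5-diphenylpyrrolidine gives (E)-4-[(2R,5R)-2,5-diphenylpyrrolidin-1-yl]but-3-en-2-one F1. KHMDS then TBSCl (THF, −78 °C) gives the C2-symmetric 1-(2,5-diphenylpyrrolidin-1-yl)-3-(tert-butyldimethylsilyloxy)buta-1,3-diene F2. Uncatalysed cycloaddition of F2 with 5 (PhMe, −20 °C → rt) gives the pyrrolidinyl cycloadduct F3, whose diene face is chosen by the phenyl groups. 1 M HCl in THF then releases 8 and the recoverable amine. No turnover is needed and there is no racemic background; if the (2R,5R) amine induces the wrong sense, its antipode is used.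

Step 6 (Mukaiyama–Michael addition). Steric congestion between the tetrasubstituted ketene acetal carbon and C5 next to quaternary C10 may stop the bimolecular addition or divert it to 1,2-addition or simple silyl transfer. The fallback makes the C4–C5 bond intramolecularly by an Ireland–Claisen rearrangement; it sets out from 9 and returns at 18, so it replaces steps 6–13.
- LDA then MeI on 9 gives the 6-methyl enone F4.
- KHMDS then 2-(phenylsulfonyl)-3-phenyloxaziridine (−78 °C) hydroxylates the α′-enolate anti to the C11 arm and gives the 8α-hydroxy-8β-methyl enone F5.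
- Luche reduction (NaBH4, CeCl3, MeOH) gives the 7β,8α-diol F6.
- Isobutyric anhydride with DMAP acylates only the secondary alcohol and gives the 7β-isobutyrate F7. If the 7α-carbinol predominates in the reduction, Mitsunobu esterification with isobutyric acid inverts and esterifies it in one operation.
- LDA (2.2 equiv) and TMSCl (THF–DMPU, −78 → 60 °C) silylate the tertiary alkoxide and rearrange the silyl ketene acetal; mild aqueous work-up gives the 8α-trimethylsilyloxy Δ6 acid F8.
- TMSCHN2 converts F8 into 18.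

The [3,3] shift delivers C4 to C5 on the face of the departing C7–O bond (β), so it sets H5 α, moves the double bond to C6=C7 and removes the C7 oxygen in one event.

Step 22 (hydroxymethyl Stille coupling). Transfer of the hydroxymethyl group from tin to the hindered (Z)-alkenylpalladium may be slow, so that protodehalogenation and Z→E isomerisation compete. The fallback installs the vinyl group first and epoxidises afterwards; it sets out from 26 and returns at 30, so it replaces steps 22–25. Stille coupling of 26 with tributyl(vinyl)stannane (Pd(PPh3)4, CuI, DMF, rt), a fast sp2 transfer, gives the (Z)-3-methyl-1,3-diene F9. Shi epoxidation of F9 with the L-fructose-derived ketone (Oxone, K2CO3, MeCN–dimethoxymethane–buffer pH 10.5, 0 °C) should oxidise only the more electron-rich trisubstituted alkene, from the face that gives the 12S,13R epoxide 30.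

**Further compounds**

F1 | step 4 | (E)-4-[(2R,5R)-2,5-diphenylpyrrolidin-1-yl]but-3-en-2-one | CC(=O)/C=C/N1[C@@H](c2ccccc2)CC[C@@H]1c1ccccc1
F2 | step 4 | (2R,5R)-1-[(1E)-3-(tert-butyldimethylsilyloxy)buta-1,3-dien-1-yl]-2,5-diphenylpyrrolidine | C=C(O[Si](C)(C)C(C)(C)C)/C=C/N1[C@@H](c2ccccc2)CC[C@@H]1c1ccccc1
F3 | step 4 | 4-(tert-butyldimethylsilyloxy)-2-[(2R,5R)-2,5-diphenylpyrrolidin-1-yl]-1-methyl-6-[2-(triisopropylsilyloxy)ethyl]cyclohex-3-ene-1-carbaldehyde | CC(C)(C)[Si](C)(C)OC1=C[C@@H](N2[C@@H](c3ccccc3)CC[C@@H]2c2ccccc2)[C@@](C)(C=O)[C@H](CCO[Si](C(C)C)(C(C)C)C(C)C)C1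
F4 | step 6 | 4,6-dimethyl-4-vinyl-5-[2-(triisopropylsilyloxy)ethyl]cyclohex-2-en-1-one (C8 methyl trans to side chain) | O=C1C=C[C@@](C)(C=C)[C@H](CCO[Si](C(C)C)(C(C)C)C(C)C)[C@H]1C
F5 | step 6 | 6-hydroxy-4,6-dimethyl-4-vinyl-5-[2-(triisopropylsilyloxy)ethyl]cyclohex-2-en-1-one (8α-OH, 8β-CH3) | O[C@@]1(C)C(=O)C=C[C@@](C)(C=C)[C@@H]1CCO[Si](C(C)C)(C(C)C)C(C)C
F6 | step 6 | 1,4-dimethyl-4-vinyl-5-[2-(triisopropylsilyloxy)ethyl]cyclohex-2-ene-1,6-diol numbered from C8 (7β-OH, 8α-OH) | O[C@@]1(C)[C@H](O)C=C[C@@](C)(C=C)[C@@H]1CCO[Si](C(C)C)(C(C)C)C(C)C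
F7 | step 6 | 7β-isobutyrate of F6 | O[C@@]1(C)[C@H](OC(=O)C(C)C)C=C[C@@](C)(C=C)[C@@H]1CCO[Si](C(C)C)(C(C)C)C(C)C
F8 | step 6 | 2-methyl-2-[2,4-dimethyl-3-[2-(triisopropylsilyloxy)ethyl]-4-(trimethylsilyloxy)-2-vinylcyclohex-5-en-1-yl]propanoic acid | C[Si](C)(C)O[C@@]1(C)C=C[C@H](C(C)(C)C(=O)O)[C@@](C)(C=C)[C@@H]1CCO[Si](C(C)C)(C(C)C)C(C)C
F9 | step 22 | methyl 2-{2-(2-methoxy-2-oxoethyl)-2,4-dimethyl-3-[(2Z)-3-methylpenta-2,4-dien-1-yl]-4-(triethylsilyloxy)cyclohexyl}-2-methylpropanoate | CC[Si](CC)(CC)O[C@@]1(C)CC[C@H](C(C)(C)C(=O)OC)[C@@](C)(CC(=O)OC)[C@@H]1C/C=C(/C)C=C
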